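## Structural features

The target is an achiral, linear tridepside: three benzene rings joined head to tail by two aryl ester bonds, from the ring A carbonyl to O4 of ring B and from the ring B carbonyl to O4 of ring C (each ring numbered as an orsellinate: C1 carbonyl carbon, C2 and C4 oxygens, C6 methyl). Rings B and C are orsellinate units with a chelated C2 hydroxyl, and ring C ends in a free salicylic-type carboxylic acid. Ring A has one oxygen more: free hydroxyls at C2 and C4, an acetate on O5 and the C6 methyl, so that only C3 carries hydrogen. There is no stereocentre, so no stereochemical relationship has to be set or kept. The fragile groups are the two depside esters and the aryl acetate (cleaved or transposed by base and nucleophiles), the O5 acetate next to the free O4 hydroxyl (acyl migration), and the ring C acid (decarboxylation once free and heated). The real difficulty is the differentiation of seven phenolic oxygens (four free, one acetylated, two in ester links) and the release of the acid at the end without base. The key step uses ring B: its C2/C4 meta oxygens, C6 methyl and C1 carboxyl are the footprint of a 1,1,3-trioxygenated butadiene (C2 to C5) added to a but-2-ynoate (C1 and C6), so both depside esters can be carried in on the two partners.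

## Logic of the disconnections

22 to 21: the three benzylic C–O bonds (two ring A ethers, the ring C ester) are cut. Benzyl is the only group that leaves under neutral, non-nucleophilic conditions, which the acetate and both depside esters demand. The forward step must be a hydrogenolysis in an aprotic solvent and must be the last step.

21 to 13 and 17: the ring B bonds C1–C2 and C5–C6 are cut. This removes the central ring and leaves each depside ester on one partner, so two branches of similar size converge and no late esterification between hindered partners is needed. The forward cycloaddition must be regioselective, and the ketene acetal must meet no acidic proton, so the free C2 hydroxyl of 17 has to be masked in the flask as 18.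

13 to 12: the O–Si bond and one C4–H bond are cut. The labile ketene acetal is thereby made in the last operation before use. The forward step must be a γ-deprotonation mild enough for the aryl acetate and the enol ester.

12 to 9 and 10: the enol ester O–C(=O) bond is cut. This separates the four-carbon unit (commercial 10) from the ring A acid. The forward acylation must go at oxygen, not at carbon, of the β-keto ester.

9 to 7: the O5–acetyl bond is cut. The acetate is placed while O2 and O4 are benzylated and the carboxyl is free, the only stage at which O5 is the sole free phenol. The carboxyl must come out of the acetylation unchanged.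

7 to 4: the C5–O bond is cut back to a C5–CHO bond, and the methyl ester is restored. An aldehyde is the simplest precursor of a phenol on an electron-rich ring. The forward oxidation must migrate the aryl group, and the hindered ester must then be hydrolysed before any acetate is present.

4 to 3: the C5–CHO bond is cut. This leads back to a simple resorcinol diether. The electrophile must enter at C5 and not at C3.

3 to 1 and 2: the two benzyl O–C bonds are cut, leading to commercial materials. Both phenols, including the chelated one, must be alkylated, so two equivalents of 2 are consumed.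

17 to 15 and 16: the aryl O–C(=O) bond of the ynoate is cut. Only O4 of 15 may be acylated; its chelated O2 hydroxyl is left free. This saves a protection and deprotection sequence on ring C compared with a fully benzylated dienophile.

15 to 14 and 2: the ester O–CH2 bond is cut. Starting from the free acid 14, and not from 1, avoids the hydrolysis of a methyl ester on a ring that decarboxylates easily. Only the carboxylate may be alkylated.

## Other disconnections considered

Alternative 1: Ring C would be cut at C2–C3 and C1–C6, with a lactone bridge leaving as carbon dioxide. In the forward direction the acylated pyrone A1 would add benzyl 3-methoxypropiolate A2 across pyrone C3 and C6, and the bridged adduct would lose CO2 to give the tridepside A3.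
- In its favour: the pyrone core comes from cheap triacetic acid lactone; the push–pull alkyne is polarised to match the pyrone; the extrusion is irreversible. A1 is bench-stable, which is better than the moisture-sensitive 13.
- Against it, structure: A3 carries a methyl ether on ring C O2 that the target lacks. Its removal would need a boron trihalide type demethylation in the presence of two depside esters and the acetate, whereas 21 needs hydrogenolysis only.
- Against it, mechanism: 2-pyrones are reluctant dienes and an alkoxypropiolate is a deactivated dienophile. Temperatures well above those of step 9 would be expected, at which the 4-acyloxy pyrone may transfer its acyl group.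
- Against it, step economy: A1 needs a ring A–B acid, hence an orthogonal carboxyl protecting group on ring B and two esterifications in one long line, so convergence is lower.
- Equal points: both plans carry both depside esters through the ring-forming step, and both form two C–C bonds and one ring.

Alternative 2: Ring A would be cut at C1–C6, C1–C2, C3–C4 and C4–C5, back to the diazo keto ester A4 and triisopropylsilyloxyethyne A5. Heating A4 with A5 would trigger a Wolff rearrangement to a vinylketene, a ketene–alkyne [2+2] addition, four-electron opening and six-electron closure, giving A6.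
- In its favour: the penta-substituted ring A is built de novo, so the position of O5 is fixed by constitution and not by an electrophilic substitution. This is better than step 2 of the chosen route. Four bonds form in one operation, and regiocontrol by ketene–ynol ether polarity is as secure as that of step 9.
- Against it, structure: A6 has O4–H free beside the O5 acetate while O2 is silylated. At the reaction temperature and in the later fluoride desilylation, acetyl migration from O5 to O4 would endanger exactly the feature that defines the target.
- Against it, mechanism and precursors: A4 combines a diazo β-keto ester, an enol acetate and a didepside aryl ester. It would be laborious to make, and the aryloxide is a good leaving group. A5 is moisture-sensitive and must be prepared.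
- Against it, step economy: two steps follow the key step (desilylation, hydrogenolysis) against one, and the whole ring B–C didepside must be carried through the diazo chemistry in one line.

Alternative 3: Ring A would be cut at C1–C6, back to the open-chain acetoxy triketo ester A7. Mild base would make chain C2 add to the C7 ketone (six-membered aldol closure), and dehydration and enolisation would give A8.
- In its favour: it follows the biosynthetic fold; ring A needs no protecting group; the closure runs at ambient temperature, milder than step 9. A8 needs one hydrogenolysis to reach the target, which equals the chosen plan.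
- Against it, mechanism: A7 is an aryl ester of a poly-β-keto acid. Claisen-type closure onto C1 or pyrone formation would expel the didepside phenoxide and break the A–B link. The C6 acetoxy group lies between two ketones and could move to an enol oxygen or be lost.
- Against it, step economy: building A7 would need polyanion acylation chemistry that an aryl ester and an acetate do not tolerate, so the route to the precursor would be longer and more fragile than steps 1 to 6.

Key step: step 9

Assumption: 12 and 13 are drawn as single (E) isomers; neither double-bond geometry survives into the arene, so mixtures would serve equally.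
Assumption: the skeletons of 13, 17 and 21 map atom for atom onto the target. The only design changes are the free ring C hydroxyl of 17 (masked in the flask as 18) and the use of 14 as the ring C source.

## Route

Step 1
Reactants: 1 methyl orsellinate (methyl 2,4-dihydroxy-6-methylbenzoate); 2 benzyl bromide
Product: 3 methyl 2,4-bis(benzyloxy)-6-methylbenzoate
Conditions: BnBr (2.5 equiv), K2CO3, DMF, 60 °C
Reagents that add atoms: benzyl bromide (second equivalent of 2) BrCc1ccccc1
Why: Twofold Williamson ether synthesis that consumes two equivalents of 2; in DMF with excess bromide the chelated C2 phenol is alkylated as well as the C4 phenol, and the methyl ester is inert.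

Step 2
Reactants: 3 methyl 2,4-bis(benzyloxy)-6-methylbenzoate
Product: 4 methyl 4,6-bis(benzyloxy)-3-formyl-2-methylbenzoate
Conditions: POCl3, DMF, 70 °C; then H2O, 50 °C
Reagents that add atoms: N,N-dimethylformamide CN(C)C=O; water O
Why: Vilsmeier–Haack formylation; C5 of the orsellinate ring is para to the C2 benzyloxy group and ortho to the C4 one, whereas C3 is flanked by two benzyloxy groups, so the chloroiminium ion should enter at C5; the ester is meta to the site and only mildly deactivating.

Step 3
Reactants: 4 methyl 4,6-bis(benzyloxy)-3-formyl-2-methylbenzoate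
Product: 7 4,6-bis(benzyloxy)-3-hydroxy-2-methylbenzoic acid, via aryl formate 5 (not isolated), via phenol methyl ester 6 (not isolated)
Conditions: mCPBA, CH2Cl2, 0 °C to rt; NaHCO3 wash; then KOH, DMSO/H2O, 80 °C (degassed); then 1 M HCl
Reagents that add atoms: mCPBA OOC(=O)c1cccc(Cl)c1; potassium hydroxide [K+].[OH-]
Why: Baeyer–Villiger (Dakin-type) oxidation, in which the electron-rich aryl group with ortho and para alkoxy donors migrates to give the formate; hot hydroxide in aqueous DMSO then cleaves the formate at once and the di-ortho-substituted methyl ester by forced acyl–oxygen hydrolysis, and benzyl ethers tolerate both stages.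

Step 4
Reactants: 7 4,6-bis(benzyloxy)-3-hydroxy-2-methylbenzoic acid
Product: 9 3-acetoxy-4,6-bis(benzyloxy)-2-methylbenzoic acid, via mixed anhydride 8 (not isolated)
Conditions: Ac2O, pyridine, DMAP (cat.), CH2Cl2, rt; then H2O/THF, rt
Reagents that add atoms: acetic anhydride CC(=O)OC(C)=O
Why: DMAP-catalysed acetylation of the only free phenol; the carboxyl group is acetylated too, but water attacks the mixed anhydride at its unhindered acetyl carbonyl and returns the hindered aryl acid, as in the acetylation of salicylic acid.

Step 5
Reactants: 9 3-acetoxy-4,6-bis(benzyloxy)-2-methylbenzoic acid; 10 methyl acetoacetate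
Product: 12 methyl (E)-3-{[3-acetoxy-4,6-bis(benzyloxy)-2-methylbenzoyl]oxy}but-2-enoate, via acid chloride 11 (not isolated)
Conditions: (COCl)2, DMF (cat.), CH2Cl2, 0 °C to rt; evaporate; then 10, Et3N, DMAP (cat.), CH2Cl2, 0 °C
Reagents that add atoms: none
Why: Acid chloride formation followed by O-acylation of a metal-free β-keto ester enolate; the hindered, donor-substituted aroyl chloride reacts through an acylium-like hard transition state and the triethylammonium enolate, lacking a chelating cation, should react at oxygen to give the enol ester.

Step 6
Reactants: 12 methyl (E)-3-{[3-acetoxy-4,6-bis(benzyloxy)-2-methylbenzoyl]oxy}but-2-enoate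
Product: 13 (3E)-4-methoxy-4-(trimethylsilyloxy)buta-1,3-dien-2-yl 3-acetoxy-4,6-bis(benzyloxy)-2-methylbenzoate
Conditions: TMSOTf, Et3N, Et2O, 0 °C to rt; decant from the ammonium salt, concentrate, use crude
Reagents that add atoms: trimethylsilyl trifluoromethanesulfonate C[Si](C)(C)OS(=O)(=O)C(F)(F)F
Why: Soft enolisation as used to make 1-alkoxy-1-silyloxy-3-oxy dienes from β-oxygenated but-2-enoates; the silyl triflate activates the conjugated ester carbonyl and the amine removes a vinylogous γ-proton from the C4 methyl, so both geometric isomers of 12 converge on the same diene; over-silylation at the acetate methyl, should it occur, would be undone by the acid work-up of step 9.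

Step 7
Reactants: 14 orsellinic acid (2,4-dihydroxy-6-methylbenzoic acid); 2 benzyl bromide
Product: 15 benzyl orsellinate (benzyl 2,4-dihydroxy-6-methylbenzoate)
Conditions: BnBr (1.05 equiv), KHCO3, DMF, rt
Reagents that add atoms: none
Why: Carboxylate alkylation (SN2); hydrogen carbonate deprotonates only the carboxylic acid and leaves both phenols protonated, and room temperature avoids decarboxylation of the acid.

Step 8
Reactants: 15 benzyl orsellinate; 16 but-2-ynoic acid
Product: 17 benzyl 4-(but-2-ynoyloxy)-2-hydroxy-6-methylbenzoate
Conditions: DCC, DMAP (cat.), CH2Cl2, 0 °C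
Reagents that add atoms: none
Why: Steglich esterification; the C4 hydroxyl is the only non-chelated phenol, the C2 hydroxyl being held in a hydrogen bond to the ester carbonyl, and low temperature with little DMAP holds back conjugate addition to the ynoate.

Step 9
Reactants: 13 (3E)-4-methoxy-4-(trimethylsilyloxy)buta-1,3-dien-2-yl 3-acetoxy-4,6-bis(benzyloxy)-2-methylbenzoate; 17 benzyl 4-(but-2-ynoyloxy)-2-hydroxy-6-methylbenzoate
Product: 21 benzyl 4-{[4-{[3-acetoxy-4,6-bis(benzyloxy)-2-methylbenzoyl]oxy}-2-hydroxy-6-methylbenzoyl]oxy}-2-hydroxy-6-methylbenzoate, via trimethylsilyl ether 18 (not isolated), via cyclohexadiene cycloadduct 19 (not isolated), via bis(trimethylsilyl) ether 20 (not isolated)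
Conditions: 17 (1.5 equiv), N,O-bis(trimethylsilyl)acetamide, PhMe, 60 °C; then 13, 120 °C (sealed tube); then 1 M HCl, THF, 0 °C
Reagents that add atoms: none
Why: Normal-electron-demand Diels–Alder benzannulation of a 1,1-dioxygenated 3-oxy diene with an alkynoate, the known route to resorcylates. The phenol of 17 is first capped as 18 so that it cannot protonate the ketene acetal. The HOMO of 13 is largest at the unsubstituted CH2 terminus and the LUMO of 18 at the methyl-bearing β-carbon, so the C5–C6 bond forms ahead of the C1–C2 bond in a concerted, asynchronous, suprafacial [4+2] closure; in the stepwise limit this is a vinylogous Mukaiyama–Michael addition followed by 6-exo-trig attack of the allenoate α-carbon on the oxocarbenium carbon. Ring B is thus closed as the cyclohexa-1,4-diene 19, whose ketal carbon is its only stereocentre and is lost again. Ionisation of the mixed ketal and loss of the C5 proton expel methanol to give arene 20; the acid work-up drives any remaining adduct the same way and hydrolyses both aryl silyl ethers. The selectivity needed is regiochemical (methyl and ester carbon adjacent, hydroxyl on the other side of C1) and is secured by the matched polarisation of the two partners. Chemoselectivity rests on the ynoate being the only electron-poor π-bond, made more electrophilic by its aryl ester, so no new stereocentre remains to be controlled.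

Step 10
Reactants: 21 benzyl 4-{[4-{[3-acetoxy-4,6-bis(benzyloxy)-2-methylbenzoyl]oxy}-2-hydroxy-6-methylbenzoyl]oxy}-2-hydroxy-6-methylbenzoate
Product: 22 4-{[4-{[3-acetoxy-4,6-dihydroxy-2-methylbenzoyl]oxy}-2-hydroxy-6-methylbenzoyl]oxy}-2-hydroxy-6-methylbenzoic acid (CNP0154030.0)
Conditions: H2 (1 atm), Pd/C, EtOAc, rt
Reagents that add atoms: none
Why: Catalytic hydrogenolysis of two aryl benzyl ethers and one benzyl ester; aryl esters and the acetate are inert to hydrogen over Pd/C, and a neutral aprotic solvent avoids transesterification and base-induced acetyl migration.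

## Compound list

1 | methyl orsellinate (methyl 2,4-dihydroxy-6-methylbenzoate) | COC(=O)c1c(C)cc(O)cc1O | starting material
2 | benzyl bromide | BrCc1ccccc1 | starting material
3 | methyl 2,4-bis(benzyloxy)-6-methylbenzoate | COC(=O)c1c(C)cc(OCc2ccccc2)cc1OCc1ccccc1 | intermediate
4 | methyl 4,6-bis(benzyloxy)-3-formyl-2-methylbenzoate | COC(=O)c1c(C)c(C=O)c(OCc2ccccc2)cc1OCc1ccccc1 | intermediate
5 | methyl 4,6-bis(benzyloxy)-3-(formyloxy)-2-methylbenzoate (not isolated) | COC(=O)c1c(C)c(OC=O)c(OCc2ccccc2)cc1OCc1ccccc1 | intermediate
6 | methyl 4,6-bis(benzyloxy)-3-hydroxy-2-methylbenzoate (not isolated) | COC(=O)c1c(C)c(O)c(OCc2ccccc2)cc1OCc1ccccc1 | intermediate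
7 | 4,6-bis(benzyloxy)-3-hydroxy-2-methylbenzoic acid | OC(=O)c1c(C)c(O)c(OCc2ccccc2)cc1OCc1ccccc1 | intermediate
8 | acetic 3-acetoxy-4,6-bis(benzyloxy)-2-methylbenzoic anhydride (not isolated) | CC(=O)OC(=O)c1c(C)c(OC(C)=O)c(OCc2ccccc2)cc1OCc1ccccc1 | intermediate
9 | 3-acetoxy-4,6-bis(benzyloxy)-2-methylbenzoic acid | CC(=O)Oc1c(C)c(C(=O)O)c(OCc2ccccc2)cc1OCc1ccccc1 | intermediate
10 | methyl acetoacetate | COC(=O)CC(C)=O | starting material
11 | 3-acetoxy-4,6-bis(benzyloxy)-2-methylbenzoyl chloride (not isolated) | CC(=O)Oc1c(C)c(C(Cl)=O)c(OCc2ccccc2)cc1OCc1ccccc1 | intermediate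
12 | methyl (E)-3-{[3-acetoxy-4,6-bis(benzyloxy)-2-methylbenzoyl]oxy}but-2-enoate | COC(=O)/C=C(\C)OC(=O)c1c(C)c(OC(C)=O)c(OCc2ccccc2)cc1OCc1ccccc1 | intermediate
13 | (3E)-4-methoxy-4-(trimethylsilyloxy)buta-1,3-dien-2-yl 3-acetoxy-4,6-bis(benzyloxy)-2-methylbenzoate | C=C(OC(=O)c1c(C)c(OC(C)=O)c(OCc2ccccc2)cc1OCc1ccccc1)/C=C(/O[Si](C)(C)C)OC | intermediate
14 | orsellinic acid (2,4-dihydroxy-6-methylbenzoic acid) | Cc1cc(O)cc(O)c1C(=O)O | starting material
15 | benzyl orsellinate (benzyl 2,4-dihydroxy-6-methylbenzoate) | Cc1cc(O)cc(O)c1C(=O)OCc1ccccc1 | intermediate
16 | but-2-ynoic acid | CC#CC(=O)O | starting material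
17 | benzyl 4-(but-2-ynoyloxy)-2-hydroxy-6-methylbenzoate | CC#CC(=O)Oc1cc(C)c(C(=O)OCc2ccccc2)c(O)c1 | intermediate
18 | benzyl 4-(but-2-ynoyloxy)-6-methyl-2-(trimethylsilyloxy)benzoate (not isolated) | CC#CC(=O)Oc1cc(C)c(C(=O)OCc2ccccc2)c(O[Si](C)(C)C)c1 | intermediate
19 | Diels–Alder adduct: 6-methoxy-6-(trimethylsilyloxy)cyclohexa-1,4-diene bearing the ring A aroyloxy group at C4, methyl at C2 and the silylated ring C aryl ester at C1; racemic at the ketal carbon (not isolated) | COC1(O[Si](C)(C)C)C=C(OC(=O)c2c(C)c(OC(C)=O)c(OCc3ccccc3)cc2OCc2ccccc2)CC(C)=C1C(=O)Oc1cc(C)c(C(=O)OCc2ccccc2)c(O[Si](C)(C)C)c1 | intermediate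
20 | bis(trimethylsilyl) ether of 21 at ring B O2 and ring C O2 (not isolated) | CC(=O)Oc1c(OCc2ccccc2)cc(OCc2ccccc2)c(C(=O)Oc2cc(C)c(C(=O)Oc3cc(C)c(C(=O)OCc4ccccc4)c(O[Si](C)(C)C)c3)c(O[Si](C)(C)C)c2)c1C | intermediate
21 | benzyl 4-{[4-{[3-acetoxy-4,6-bis(benzyloxy)-2-methylbenzoyl]oxy}-2-hydroxy-6-methylbenzoyl]oxy}-2-hydroxy-6-methylbenzoate | CC(=O)Oc1c(OCc2ccccc2)cc(OCc2ccccc2)c(C(=O)Oc2cc(C)c(C(=O)Oc3cc(C)c(C(=O)OCc4ccccc4)c(O)c3)c(O)c2)c1C | intermediate
22 | 4-{[4-{[3-acetoxy-4,6-dihydroxy-2-methylbenzoyl]oxy}-2-hydroxy-6-methylbenzoyl]oxy}-2-hydroxy-6-methylbenzoic acid (CNP0154030.0) | CC(=O)Oc1c(O)cc(O)c(C(=O)Oc2cc(C)c(C(=O)Oc3cc(C)c(C(=O)O)c(O)c3)c(O)c2)c1C | target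

## Step count and least certain steps

Total: 10 steps. Longest linear sequence: 8 steps (steps 1 to 6, 9 and 10); the ring C branch (steps 7 and 8) joins at step 9.

Step 9 (key step). Thermal decay of the silyl ketene acetal (desilylation, acyl or silyl shifts) may outrun a cycloaddition that is slowed by the β-methyl group of the ynoate and by the weak acyloxy donor at C3 of the diene. Fallback: setting out from 17, its silyl ether 18 would be heated with commercial 1-methoxy-1,3-bis(trimethylsilyloxy)buta-1,3-diene, a stronger diene that forms the same two ring B bonds. Acid work-up should give benzyl 4-[(2,4-dihydroxy-6-methylbenzoyl)oxy]-2-hydroxy-6-methylbenzoate F1. Its only non-chelated phenol (ring B O4) would then be acylated with acid chloride 11, made from 9 as in step 5 (pyridine, CH2Cl2, 0 °C), a classical depside esterification that returns to the route at 21.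

Step 6. Hydrolytic loss of the trimethylsilyl ketene acetal during removal of the ammonium salt and concentration is the likely failure, since the diene cannot be distilled. Fallback: setting out from 12, silylation with TBSOTf and Et3N would give the sturdier (3E)-4-(tert-butyldimethylsilyloxy)-4-methoxybuta-1,3-dien-2-yl 3-acetoxy-4,6-bis(benzyloxy)-2-methylbenzoate F2, which tolerates filtration and storage. Cycloaddition with 18 as in step 9 and acid work-up would give the ring B O2 tert-butyldimethylsilyl ether of 21 F3. A separate desilylation with Et3N·3HF in THF returns to the route at 21.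

Step 5. Competing acylation at carbon C2 of the acetoacetate, or self-condensation of the enolate while the hindered chloride reacts slowly, would lower the amount of enol ester. Fallback: setting out from 9, Markovnikov addition of the carboxylic acid to methyl but-3-ynoate ([RuCl2(p-cymene)]2, tri(2-furyl)phosphine, Na2CO3, PhMe, 60 °C) would give methyl 3-{[3-acetoxy-4,6-bis(benzyloxy)-2-methylbenzoyl]oxy}but-3-enoate F4 with no enolate involved. Its doubly activated C2 methylene would be silylated under the conditions of step 6, returning to the route at 13 and bypassing 12.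

Step 2. Incomplete formylation of a ring that carries a meta ester, or partial attack at C3, is possible with the weak chloroiminium electrophile. Fallback: setting out from 3, bromination with NBS (MeCN, 0 °C), a stronger and reliably para-directed electrophile, would give methyl 4,6-bis(benzyloxy)-3-bromo-2-methylbenzoate F5. Hydroxylation of the bromide (Pd2(dba)3, t-BuXPhos, KOH, 1,4-dioxane/H2O, 100 °C) would give phenol 6, and the hot hydroxide stage of step 3 then returns to the route at 7.

Step 10. Slow cleavage of the hindered ring A benzyl ethers may give time for acetyl migration from O5 to the newly freed O4, or for partial loss of the acetate. Fallback: setting out from 21, Lewis acid debenzylation with BCl3 and pentamethylbenzene as cation scavenger (CH2Cl2, −78 °C) is fast and non-basic and would give 22 directly; no new compound arises on this detour (entry F0).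

## Further compounds

F1 | step 9 | benzyl 4-[(2,4-dihydroxy-6-methylbenzoyl)oxy]-2-hydroxy-6-methylbenzoate (benzyl lecanorate) | Cc1cc(O)cc(O)c1C(=O)Oc1cc(C)c(C(=O)OCc2ccccc2)c(O)c1
F2 | step 6 | (3E)-4-(tert-butyldimethylsilyloxy)-4-methoxybuta-1,3-dien-2-yl 3-acetoxy-4,6-bis(benzyloxy)-2-methylbenzoate | C=C(OC(=O)c1c(C)c(OC(C)=O)c(OCc2ccccc2)cc1OCc1ccccc1)/C=C(/O[Si](C)(C)C(C)(C)C)OC
F3 | step 6 | ring B O2 tert-butyldimethylsilyl ether of 21 | CC(=O)Oc1c(OCc2ccccc2)cc(OCc2ccccc2)c(C(=O)Oc2cc(C)c(C(=O)Oc3cc(C)c(C(=O)OCc4ccccc4)c(O)c3)c(O[Si](C)(C)C(C)(C)C)c2)c1C
F4 | step 5 | methyl 3-{[3-acetoxy-4,6-bis(benzyloxy)-2-methylbenzoyl]oxy}but-3-enoate | COC(=O)CC(=C)OC(=O)c1c(C)c(OC(C)=O)c(OCc2ccccc2)cc1OCc1ccccc1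
F5 | step 2 | methyl 4,6-bis(benzyloxy)-3-bromo-2-methylbenzoate | COC(=O)c1c(C)c(Br)c(OCc2ccccc2)cc1OCc1ccccc1
F0 | step 10 | none | none
A1 | alternative 1 | 6-methyl-2-oxo-2H-pyran-4-yl 4-{[3-acetoxy-4,6-bis(benzyloxy)-2-methylbenzoyl]oxy}-2-(benzyloxy)-6-methylbenzoate | CC(=O)Oc1c(OCc2ccccc2)cc(OCc2ccccc2)c(C(=O)Oc2cc(C)c(C(=O)Oc3cc(C)oc(=O)c3)c(OCc3ccccc3)c2)c1C
A2 | alternative 1 | benzyl 3-methoxyprop-2-ynoate | COC#CC(=O)OCc1ccccc1
A3 | alternative 1 | benzyl 4-{[4-{[3-acetoxy-4,6-bis(benzyloxy)-2-methylbenzoyl]oxy}-2-(benzyloxy)-6-methylbenzoyl]oxy}-2-methoxy-6-methylbenzoate | CC(=O)Oc1c(OCc2ccccc2)cc(OCc2ccccc2)c(C(=O)Oc2cc(C)c(C(=O)Oc3cc(C)c(C(=O)OCc4ccccc4)c(OC)c3)c(OCc3ccccc3)c2)c1C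
A4 | alternative 2 | (E)-5-acetoxy-2-diazo-4-methyl-3-oxopent-4-enoate of the benzyl-protected ring B–C didepside phenol | CC(=O)O/C=C(\C)C(=O)C(=[N+]=[N-])C(=O)Oc1cc(C)c(C(=O)Oc2cc(C)c(C(=O)OCc3ccccc3)c(OCc3ccccc3)c2)c(OCc2ccccc2)c1
A5 | alternative 2 | triisopropylsilyloxyethyne | C#CO[Si](C(C)C)(C(C)C)C(C)C
A6 | alternative 2 | tridepside with ring A O2 triisopropylsilylated, O4 free, O5 acetylated, rings B and C benzyl-protected | CC(=O)Oc1c(O)cc(O[Si](C(C)C)(C(C)C)C(C)C)c(C(=O)Oc2cc(C)c(C(=O)Oc3cc(C)c(C(=O)OCc4ccccc4)c(OCc4ccccc4)c3)c(OCc3ccccc3)c2)c1C
A7 | alternative 3 | 6-acetoxy-3,5,7-trioxooctanoate of the benzyl-protected ring B–C didepside phenol (racemic at C6) | CC(=O)OC(C(C)=O)C(=O)CC(=O)CC(=O)Oc1cc(C)c(C(=O)Oc2cc(C)c(C(=O)OCc3ccccc3)c(OCc3ccccc3)c2)c(OCc2ccccc2)c1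
A8 | alternative 3 | tridepside with ring A complete, rings B and C benzyl-protected | CC(=O)Oc1c(O)cc(O)c(C(=O)Oc2cc(C)c(C(=O)Oc3cc(C)c(C(=O)OCc4ccccc4)c(OCc4ccccc4)c3)c(OCc3ccccc3)c2)c1C
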